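**Retrosynthetic overview**
1. Numbering: C1 lactone C=O, C2 CH2, C3 H–C–O2, C4 CH3–C–O(lactone), C5 ring CH2, C6 CH3–C(chain)–O1, chain C7–C15.
2. Chain: C8–C9 comes from cross-metathesis and diimide. C6–C7 comes from axial allylation of the cyclic peroxycarbenium ion of ketal 9, which sets C6 from C4.
3. 1,2-Dioxane: O1–O2 is inserted aerobically into the C3–C6 bond of cyclobutanol 5, so the four-membered ring C3–C4–C5–C6 becomes the six-membered ring O1–O2–C3–C4–C5–C6. The C3 ring fusion is then proof-read by a reversible oxa-Michael addition.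
4. Enabling feature: C3–C6 form a four-carbon unit cis-fused to the butanolide along C3–C4, with O–O bridging its ends. C6 is fully substituted and O-bearing, so it can pass through the ketone/hemiketal level. C3 is secondary, which directs the β-scission, and it is β to C1=O, so its C–O bond is reversible.
5. Cyclobutane: ketene + α-angelica lactone [2+2]. C4, the only stereocentre carried through, comes from a ketoreductase resolution. Ring order: lactone (bought) → cyclobutane → dioxane.

Key step: step 4

Assumption: a ketoreductase that selectively reduces the (1R,5R) enantiomer of ketone 3 is assumed to be found in a commercial enzyme panel.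

**Step 1**
Reactants: 1 α-angelica lactone
Product: 3 (±)-1-methyl-2-oxabicyclo[3.2.0]heptane-3,6-dione (cis-fused), via dichlorocyclobutanone 2 (not isolated)
Conditions: Cl3CCOCl, Zn–Cu, DME/Et2O, 0 °C → rt; filter, concentrate; Zn, AcOH, rt
Reagents that add atoms: trichloroacetyl chloride, ClC(Cl)(Cl)C(Cl)=O
Why: Ketene–alkene [2+2] cycloaddition followed by reductive dechlorination: the ketene carbonyl carbon bonds to the nucleophilic CH terminus (C3) and CCl2 to the O-bearing carbon (C4) of the enol ester, suprafacial addition to the ring alkene gives the only possible cis fusion of C3/C4 (racemic), and in acetic acid the zinc enolate should be protonated before it can expel the lactone carboxylate.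

**Step 2**
Reactants: 3 (±)-1-methyl-2-oxabicyclo[3.2.0]heptane-3,6-dione
Product: 4 (1S,5S)-1-methyl-2-oxabicyclo[3.2.0]heptane-3,6-dione
Conditions: ketoreductase (KRED), NADP+ (cat.), i-PrOH, phosphate buffer pH 7, 30 °C, stopped near half conversion; SiO2
Reagents that add atoms: none
Why: Enzymatic kinetic resolution (ketoreductase class) of a bicyclo[3.2.0] cyclobutanone, a classical substrate type for these enzymes: the (1R,5R) ketone is reduced, and the (1S,5S) ketone, which carries C4 of the target, is left and separated.

**Step 3**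
Reactants: 4 (1S,5S)-1-methyl-2-oxabicyclo[3.2.0]heptane-3,6-dione
Product: 5 (1S,5R,6R)-6-hydroxy-1,6-dimethyl-2-oxabicyclo[3.2.0]heptan-3-one
Conditions: MeMgBr, LaCl3·2LiCl, THF, −78 °C; AcOH quench at −78 °C
Reagents that add atoms: methylmagnesium bromide, C[Mg]Br
Why: Lanthanide-assisted Grignard 1,2-addition: the strained ketone reacts far faster than the lactone, enolisation and E1cB loss of the β-acyloxy group are suppressed, convex-face attack puts CH3 exo (a centre erased in step 4), and the cold acidic quench keeps the alkoxide from shifting the acyl group between the two cis tertiary oxygens on C4 and C6, which would racemise 5.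

**Step 4**
Reactants: 5 (1S,5R,6R)-6-hydroxy-1,6-dimethyl-2-oxabicyclo[3.2.0]heptan-3-one
Product: 7 (3S,4aS,7aS)-3-hydroxy-3,4a-dimethyltetrahydro-3H-furo[3,2-c][1,2]dioxin-6(4H)-one, via hydroperoxy ketone 6 (not isolated)
Conditions: Co(acac)2 (cat.), O2 (1 atm), toluene, 40 °C
Reagents that add atoms: dioxygen, O=O
Why: This is the aerobic cobalt-catalysed oxidative ring expansion of a cyclobutanol to a 1,2-dioxan-3-ol (four-ring counterpart of the cyclopropanol → 1,2-dioxolan-3-ol oxygenation): the Co(III) alkoxide of 5 releases the C6–O• radical, strain-driven β-scission opens the ring, the carbon radical takes up triplet O2, and hydroperoxide 6 adds to the methyl ketone just formed. The required regioselectivity (C6–C3, not C6–C5 or C6–CH3) is secured by the substrate, because only C3 gives a secondary radical, C5 would be a neopentyl-type primary one, and loss of CH3• releases no strain. The dioxane closes by 6-exo-trig addition of C3–OOH to the C6 carbonyl, so both oxygen atoms of O2 end up in the former C3–C6 bond while the lactone and C4 (S) stay untouched. At C3, O2 capture by a planar radical has no barrier and cannot be steered, so the control element is the ring fusion: only the hydroperoxide syn to the C5 arm closes to the unstrained cis-fused bicycle 7, and because C3–O is β to the lactone carbonyl, material from anti capture (which can only close trans-fused) is brought to the same fusion in step 5. C6 is a hemiketal centre under anomeric equilibrium (axial OH drawn) and is deliberately left at the ketone level, to be erased and reset in step 6. Chemoselectivity rests on timing, since no alkene, phenol or secondary alcohol is present yet.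

**Step 5**
Reactants: 7 peroxy-hemiketal lactone
Product: 9 (3S,4aS,7aS)-3-methoxy-3,4a-dimethyltetrahydro-3H-furo[3,2-c][1,2]dioxin-6(4H)-one, via hydroperoxy-ketal butenolide 8 (not isolated)
Conditions: PPTS (cat.), MeOH, rt; concentrate; Et2NH (cat.), CF3CH2OH, rt
Reagents that add atoms: methanol, CO
Why: Acid-catalysed exchange of the hemiketal OH for OMe gives a storable peroxyketal, and the amine/fluoro-alcohol stage runs a reversible E1cB/oxa-Michael shuttle through 8 (6-exo-trig) in which the three-atom tether C5–C6–O1 can reach C3 of the butenolide only from its own face, which fixes the cis fusion (C3 S) whichever face captured O2.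

**Step 6**
Reactants: 9 methoxy peroxyketal lactone
Product: 10 (3R,4aS,7aS)-3-allyl-3,4a-dimethyltetrahydro-3H-furo[3,2-c][1,2]dioxin-6(4H)-one
Conditions: allylSiMe3, TMSOTf (cat.), CH2Cl2, −78 °C
Reagents that add atoms: allyltrimethylsilane, C=CC[Si](C)(C)C
Why: Hosomi–Sakurai substitution through the cyclic peroxycarbenium ion: in the favoured half-chair C4–CH3 and C3–CH2 are pseudo-equatorial and C4–O(lactone) is pseudo-axial, so chair-forming axial attack at C6 comes from the face of the lactone oxygen, whereas the other face would need a syn-axial contact with C4–CH3, and this places the new chain cis to the lactone oxygen (C6 R).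

**Step 7**
Reactants: 11 octa-1,7-diene; 12 4-iodophenol
Product: 14 4-(oct-7-en-1-yl)phenol, via B-alkyl borane 13 (not isolated)
Conditions: 11 (excess), 9-BBN-H, THF, 0 °C → rt; then 12, PdCl2(dppf) (cat.), aq. K3PO4, DMF, 50 °C
Reagents that add atoms: none
Why: B-alkyl Suzuki–Miyaura coupling: 9-BBN adds anti-Markovnikov to one terminus of the diene used in excess, the borane couples with the aryl iodide, the free phenol is tolerated as its phenoxide, and no stereocentre is formed.

**Step 8**
Reactants: 10 allyl peroxide lactone; 14 4-(oct-7-en-1-yl)phenol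
Product: 15 (3R,4aS,7aS)-3-[(2E)-9-(4-hydroxyphenyl)non-2-en-1-yl]-3,4a-dimethyltetrahydro-3H-furo[3,2-c][1,2]dioxin-6(4H)-one (E drawn)
Conditions: Grubbs II (cat.), 14 (excess), CH2Cl2, 40 °C
Reagents that add atoms: none
Why: Olefin cross-metathesis of two terminal alkenes, driven by loss of ethene and an excess of 14; dialkyl peroxides, lactones and free phenols are tolerated by the ruthenium carbene, and the alkene geometry is irrelevant because the alkene is saturated next.

**Step 9**
Reactants: 15 unsaturated plakortolide precursor
Product: 16 plakortolide F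
Conditions: KO2CN=NCO2K, AcOH, MeOH/CH2Cl2, 0 °C → rt
Reagents that add atoms: none
Why: Diimide reduction: concerted syn transfer of H2 to the unpolarised C=C spares the O–O bond (which catalytic hydrogenation would cleave), the lactone and the arene, and touches no stereocentre.

**Compound list**
1 | α-angelica lactone, 5-methylfuran-2(3H)-one | CC1=CCC(=O)O1 | starting material
2 | (±)-7,7-dichloro-1-methyl-2-oxabicyclo[3.2.0]heptane-3,6-dione, cis-fused, both enantiomers written | O=C1C[C@@H]2C(=O)C(Cl)(Cl)[C@]2(C)O1.O=C1C[C@H]2C(=O)C(Cl)(Cl)[C@@]2(C)O1 | intermediate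
3 | (±)-1-methyl-2-oxabicyclo[3.2.0]heptane-3,6-dione, cis-fused, both enantiomers written | O=C1C[C@@H]2C(=O)C[C@]2(C)O1.O=C1C[C@H]2C(=O)C[C@@]2(C)O1 | intermediate
4 | (1S,5S)-1-methyl-2-oxabicyclo[3.2.0]heptane-3,6-dione | O=C1C[C@@H]2C(=O)C[C@]2(C)O1 | intermediate
5 | (1S,5R,6R)-6-hydroxy-1,6-dimethyl-2-oxabicyclo[3.2.0]heptan-3-one | O=C1C[C@@H]2[C@](C)(O)C[C@]2(C)O1 | intermediate
6 | (4S,5S)-4-hydroperoxy-5-methyl-5-(2-oxopropyl)oxolan-2-one | CC(=O)C[C@]1(C)OC(=O)C[C@@H]1OO | intermediate
7 | (3S,4aS,7aS)-3-hydroxy-3,4a-dimethyltetrahydro-3H-furo[3,2-c][1,2]dioxin-6(4H)-one (axial-OH anomer drawn) | C[C@@]1(O)C[C@]2(C)OC(=O)C[C@@H]2OO1 | intermediate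
8 | (5S)-5-(2-hydroperoxy-2-methoxypropyl)-5-methylfuran-2(5H)-one (ketal carbon: both epimers) | COC(C)(OO)C[C@]1(C)OC(=O)C=C1 | intermediate
9 | (3S,4aS,7aS)-3-methoxy-3,4a-dimethyltetrahydro-3H-furo[3,2-c][1,2]dioxin-6(4H)-one (axial-OMe anomer drawn) | C[C@@]1(OC)C[C@]2(C)OC(=O)C[C@@H]2OO1 | intermediate
10 | (3R,4aS,7aS)-3-allyl-3,4a-dimethyltetrahydro-3H-furo[3,2-c][1,2]dioxin-6(4H)-one | C[C@@]1(CC=C)C[C@]2(C)OC(=O)C[C@@H]2OO1 | intermediate
11 | octa-1,7-diene | C=CCCCCC=C | starting material
12 | 4-iodophenol | Oc1ccc(I)cc1 | starting material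
13 | 9-(oct-7-en-1-yl)-9-borabicyclo[3.3.1]nonane | C=CCCCCCCB1C2CCCC1CCC2 | intermediate
14 | 4-(oct-7-en-1-yl)phenol | C=CCCCCCCc1ccc(O)cc1 | intermediate
15 | (3R,4aS,7aS)-3-[(2E)-9-(4-hydroxyphenyl)non-2-en-1-yl]-3,4a-dimethyltetrahydro-3H-furo[3,2-c][1,2]dioxin-6(4H)-one | C[C@@]1(C/C=C/CCCCCCc2ccc(O)cc2)C[C@]2(C)OC(=O)C[C@@H]2OO1 | intermediate
16 | plakortolide F, (3R,4aS,7aS)-3-[9-(4-hydroxyphenyl)nonyl]-3,4a-dimethyltetrahydro-3H-furo[3,2-c][1,2]dioxin-6(4H)-one | C[C@@]1(CCCCCCCCCc2ccc(O)cc2)C[C@]2(C)OC(=O)C[C@@H]2OO1 | target

Total steps: 9. Longest linear sequence: 8 (steps 1–6, 8, 9).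

**Steps most likely to fail**

Step 4. Three processes may go wrong:
- O2 capture at C3 without facial preference.
- Cobalt-induced dehydration of the secondary hydroperoxide.
- Slow acyl shift in 5 under Lewis-acidic cobalt, with erosion of enantiopurity.

The fallback sets out from 5 and returns at 8, and thus at 9. The same C3–C6 bond is cut without O2, and the O–O unit is brought in as H2O2. Hypoiodite alkoxy-radical fragmentation of 5 (PhI(OAc)2, I2, visible light, CH2Cl2) gives the γ-iodo ketone F1. Et3N then removes HI to give the butenolide ketone F2. Urea–H2O2 with catalytic camphorsulfonic acid in MeOH converts the ketone into hydroperoxy ketal 8, and the amine stage of step 5 closes it to 9. The ring fusion is then fixed by the tether alone.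

Step 6. Three processes may go wrong:
- Lewis-acid-triggered heterolysis of the O–O bond (Hock/Criegee-type fragmentation).
- Loss of methanol by proton loss from C5.
- Attack on both faces of the cation.

The fallback sets out from 5, passes through the butenolide ketone F2 made as above, and returns at 10. The C6–C7 bond is made on the ketone, and the peroxide is installed afterwards. Indium-mediated Barbier allylation of F2 (allyl bromide, In, THF/H2O) gives the tertiary homoallylic alcohol F3. Acid-catalysed perhydrolysis (ethereal H2O2, cat. H2SO4) gives the tertiary hydroperoxide F4 through the C6 cation. Et3N in CF3CH2OH closes F4 by oxa-Michael addition to 10, together with its C6 epimer F5, which must be removed by chromatography. The cost of this fallback is the loss of stereocontrol at C6.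

Step 1. Three processes may go wrong:
- Isomerisation or oligomerisation of the enol lactone by zinc salts.
- Sluggish cycloaddition of the deactivated enol ester.
- Reductive β-elimination of the lactone carboxylate during dechlorination.

The fallback sets out from 1 and returns at 3. It is a chlorine-free keteniminium [2+2] cycloaddition (N,N-dimethylacetamide, Tf2O, 2,4,6-collidine, ClCH2CH2Cl, reflux) that gives the cyclobutaniminium triflate F6. Aqueous NaHCO3 hydrolyses F6 to 3, so no zinc enolate is ever formed.

**Further compounds**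
F1 | step 4 | (5S)-4-iodo-5-methyl-5-(2-oxopropyl)oxolan-2-one (both C4 epimers) | CC(=O)C[C@]1(C)OC(=O)CC1I
F2 | step 4 | (5S)-5-methyl-5-(2-oxopropyl)furan-2(5H)-one | CC(=O)C[C@]1(C)OC(=O)C=C1
F3 | step 6 | (5S)-5-(2-hydroxy-2-methylpent-4-en-1-yl)-5-methylfuran-2(5H)-one (both carbinol epimers) | C=CCC(C)(O)C[C@]1(C)OC(=O)C=C1
F4 | step 6 | (5S)-5-(2-hydroperoxy-2-methylpent-4-en-1-yl)-5-methylfuran-2(5H)-one (both epimers) | C=CCC(C)(OO)C[C@]1(C)OC(=O)C=C1
F5 | step 6 | (3S,4aS,7aS)-3-allyl-3,4a-dimethyltetrahydro-3H-furo[3,2-c][1,2]dioxin-6(4H)-one | C[C@]1(CC=C)C[C@]2(C)OC(=O)C[C@@H]2OO1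
F6 | step 1 | (±)-N,N-dimethyl-(1-methyl-3-oxo-2-oxabicyclo[3.2.0]heptan-6-ylidene)ammonium triflate, both enantiomers written | O=C1C[C@@H]2C(=[N+](C)C)C[C@]2(C)O1.O=C1C[C@H]2C(=[N+](C)C)C[C@@]2(C)O1.[O-]S(=O)(=O)C(F)(F)F.[O-]S(=O)(=O)C(F)(F)F
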